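**Plan**

- Numbering for each half: ring A = C1 (isopropyl), C2, C3, C4 (OH and C12H2O), C5, C10; ring B = C5, C6 (lactone C=O), O, C7, C8 (bears carboxyl C11), C9, C10. Primes mark the half whose C12′ oxygen is acylated. The halves are mirror images: (1R,4S,5S,10S) and (1′S,4′R,5′R,10′R).
- Retrosynthesis: cut the ester C11–O–C12′; in each half take the lactone back to the enol ether C5=C6H; cut O–C7 while re-forming C5–C9 (retro-Claisen, in reverse); then cut C9–C10/C5–C9 (ylide cyclopropanation), C4–C12 (hydroxymethyl Grignard) and C5–C6 (Baylis–Hillman) back to cryptone and 4-isopropylcyclohexanone.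
- Enabling feature: ring B holds O–C7H2–C8(C11)=C9H–C10 together with C5–C6(=O). With C6 at the aldehyde level this is a 2,5-dihydrooxepine, which maps onto a cyclopropane C5–C9–C10 fused to ring A with the C6 formyl group on C5 cis to a 1-(alkoxycarbonyl)vinyl group (C8=C7) on C9.
- Forward: one batch of an allylic sulfonium salt serves both series; ring A is bought, the cyclopropane is built on it, the C4 diol is installed, ring B arises by [3,3] ring expansion (step 12, mirrored in step 24) and is oxidised to the lactone; the two enantiomeric halves are then esterified and deprotected.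
- Stereochemistry: C1 from enantiotopos-selective deprotonation of the achiral ketone with either antipode of a chiral lithium amide; C10 by ylide attack anti to isopropyl; C4 by Grignard addition anti to the cyclopropane; C5 by axial protonation giving the trans ring fusion, which is also the more stable epimer.

Key step: step 12

Assumption: the sense of the lithium amide deprotonation is taken from 4-tert-butylcyclohexanone ((R,R)-amide gives the (S)-enol ether); if it were reversed for the isopropyl ketone, the two amides would be exchanged between the series.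

**Reagent (prepared once for both series)**

Step 1
Reactants: 1 2-(bromomethyl)acrylic acid; 2 2-(trimethylsilyl)ethanol
Product: 4 2-(trimethylsilyl)ethyl 2-(bromomethyl)acrylate, via 2-(bromomethyl)acryloyl chloride 3 (not isolated)
Conditions: (COCl)2, N,N-dimethylformamide (cat.), CH2Cl2, 0 °C → rt; concentrate; then 2, 2,6-lutidine, CH2Cl2, 0 °C
Reagents that add atoms: none
Why: Acid chloride formation followed by acylation of the primary alcohol; a hindered, non-nucleophilic base is used because nucleophilic acyl-transfer catalysts would attack the allylic bromide in SN2′ fashion.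

Step 2
Reactants: 4 2-(trimethylsilyl)ethyl 2-(bromomethyl)acrylate
Product: 5 1-{2-[(2-trimethylsilylethoxy)carbonyl]allyl}tetrahydrothiophenium bromide
Conditions: tetrahydrothiophene (1.5 equiv), acetone, rt; the precipitated salt is filtered off, washed with Et2O and stored cold
Reagents that add atoms: tetrahydrothiophene, C1CCSC1
Why: S-Alkylation of the sulfide by the allylic bromide (SN2 and SN2′ attack give the same product) should deliver the sulfonium salt as a solid that is isolated in one batch large enough for the cyclopropanations of both enantiomeric series.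

**Series A (acid half, from (R)-cryptone)**

Step 3
Reactants: 6 4-isopropylcyclohexanone
Product: 8 (S)-4-isopropyl-1-(trimethylsilyloxy)cyclohex-1-ene, via lithium (S)-enolate 7 (not isolated)
Conditions: (R,R)-bis(1-phenylethyl)amine, n-BuLi, LiCl, THF, −78 °C; 6; then Me3SiCl, −78 °C
Reagents that add atoms: chlorotrimethylsilane, C[Si](C)(C)Cl
Why: Enantiotopos-selective deprotonation of the achiral ketone by a C2-symmetric chiral lithium amide (asymmetric desymmetrisation) and O-silylation of the enolate; the amide antipode fixes C1, here giving the enol ether that corresponds to (R)-cryptone.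

Step 4
Reactants: 8 (S)-4-isopropyl-1-(trimethylsilyloxy)cyclohex-1-ene
Product: 9 (R)-cryptone [(R)-4-isopropylcyclohex-2-en-1-one]
Conditions: Pd(OAc)2 (10 mol %), O2 (1 atm), DMSO, rt
Reagents that add atoms: none
Why: Saegusa–Ito dehydrogenation in its aerobic catalytic form; the palladium enolate undergoes β-hydride elimination, so the double bond forms on the enol ether side and the C1 stereocentre is not touched.

Step 5
Reactants: 9 (R)-cryptone; 10 formaldehyde (37 % aqueous)
Product: 11 (R)-2-(hydroxymethyl)-4-isopropylcyclohex-2-en-1-one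
Conditions: 4-(dimethylamino)pyridine (0.2 equiv), THF/H2O (1:1), rt
Reagents that add atoms: none
Why: Morita–Baylis–Hillman reaction: the pyridine adds to C10, the enolate carbon C5 adds to formaldehyde and elimination returns the catalyst; no stereocentre is formed and C1 is unaffected under these weakly basic conditions.

Step 6
Reactants: 11 (R)-2-(hydroxymethyl)-4-isopropylcyclohex-2-en-1-one
Product: 12 (R)-2-[(tert-butyldimethylsilyloxy)methyl]-4-isopropylcyclohex-2-en-1-one
Conditions: t-BuMe2SiCl, imidazole, CH2Cl2, 0 °C → rt
Reagents that add atoms: tert-butyldimethylsilyl chloride, CC(C)(C)[Si](C)(C)Cl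
Why: Standard silylation of a primary alcohol, which prevents O-alkylation of the hydroxymethyl group in the basic cyclopropanation that follows.

Step 7
Reactants: 5 sulfonium bromide; 12 silyl ether of series A
Product: 13 cyclopropyl ketone of series A (cyclopropane C5–C9–C10 anti to isopropyl; acrylate exo on C9)
Conditions: 5 (1.3 equiv), Cs2CO3, MeCN, 0 °C → rt
Reagents that add atoms: none
Why: Michael-initiated ring closure with the allylic sulfonium ylide released from salt 5 by the carbonate (sulfur-ylide cyclopropanation of an enone): the ylide carbon C9 adds to C10 anti to the C1 isopropyl group, the C5 enolate displaces the sulfide at C9 (3-exo-tet), and the acrylate settles trans to the ring acyl carbon C4, that is exo and cis to C6, which fixes C5, C9 and C10 relative to C1.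

Step 8
Reactants: 13 cyclopropyl ketone of series A
Product: 15 C4,C12-diol of series A (C12 cis to C6; tertiary hydroxyl cis to the cyclopropane), via silane adduct 14 (not isolated)
Conditions: (i-PrO)Me2SiCH2MgCl, CeCl3, THF, −78 → 0 °C; then 30 % H2O2, KF, KHCO3, THF/MeOH, rt
Reagents that add atoms: (isopropoxydimethylsilyl)methylmagnesium chloride, CC(C)O[Si](C)(C)C[Mg]Cl; hydrogen peroxide, OO
Why: 1,2-Addition of a hydroxymethyl anion equivalent (silylmethyl Grignard reagent, faster at the ketone than at the ester) on the carbonyl face anti to the cyclopropane sets C4 with C12 cis to C6, and Tamao–Fleming oxidation then converts the C–Si bond into the primary alcohol.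

Step 9
Reactants: 15 C4,C12-diol of series A
Product: 16 isopropylidene ketal of series A
Conditions: 2-methoxypropene, pyridinium p-toluenesulfonate (cat.), CH2Cl2, 0 °C
Reagents that add atoms: 2-methoxypropene, COC(C)=C
Why: Acid-catalysed ketalisation of the 1,2-diol through the primary mixed ketal, run cold with a weak acid so that the tertiary cyclopropylcarbinyl C4–O bond is not ionised.

Step 10
Reactants: 16 isopropylidene ketal of series A
Product: 17 C6 primary alcohol of series A
Conditions: HF·pyridine, pyridine, THF, 0 °C → rt
Reagents that add atoms: none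
Why: Desilylation of the primary silyl ether with amine-buffered hydrogen fluoride, which does not fragment the 2-(trimethylsilyl)ethyl ester (that needs unsolvated fluoride) and leaves the ketal in place.

Step 11
Reactants: 17 C6 primary alcohol of series A
Product: 18 cis-vinylcyclopropanecarbaldehyde of series A
Conditions: Dess–Martin periodinane, CH2Cl2, 0 °C; cold aqueous NaHCO3/Na2S2O3 work-up
Reagents that add atoms: none
Why: Dess–Martin oxidation of the neopentyl-type primary alcohol to the non-enolisable aldehyde under neutral, cold conditions, so that the thermally labile aldehyde can be handled before it rearranges.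

Step 12
Reactants: 18 cis-vinylcyclopropanecarbaldehyde of series A
Product: 19 ring-fused 2,5-dihydrooxepine of series A
Conditions: PhMe, 70 °C, argon, base-washed glassware
Reagents that add atoms: none
Why: A concerted [3,3] sigmatropic shift (retro-Claisen rearrangement) runs through a boat-like six-atom array O=C6–C5–C9–C8=C7: the formyl oxygen bonds to C7 while the cyclopropane bond C5–C9 breaks, leaving C5=C6 as an enol ether and C8=C9 as the ester-conjugated alkene. The closest known reaction type is the thermal valence isomerisation of cis-2-vinylcyclopropanecarbaldehydes to 2,5-dihydrooxepines, the oxygen counterpart of the cis-divinylcyclopropane rearrangement. Ring B (O, C6, C5, C10, C9, C8, C7) is closed by pericyclic ring expansion of the three-membered ring, not by an ionic cyclisation of an open chain. No stereocentre is created: C1, C4 and C10 are carried through unchanged and C5 becomes sp2. The step needs the formyl and vinyl groups cis on the cyclopropane and a single carbonyl group in the array; the exo geometry from step 7 secures the first, and the former ketone, now the C4 ketal and trans to the vinyl group in any case, secures the second. Release of the strain of a fully substituted, cis-crowded cyclopropane and the gain of a trisubstituted enol ether and a trisubstituted conjugated enoate should place the equilibrium on the side of 19.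

Step 13
Reactants: 19 ring-fused 2,5-dihydrooxepine of series A
Product: 20 trans-fused lactone of series A (1R,4S,5S,10S)
Conditions: pyridinium chlorochromate [C5H5NH][CrO3Cl], 4 Å molecular sieves, CH2Cl2, rt
Reagents that add atoms: pyridinium chlorochromate, [O-][Cr](=O)(=O)Cl.c1cc[nH+]cc1
Why: Oxidation of a cyclic enol ether to the lactone by hexavalent chromium (known for dihydropyrans and glycals): C5 is protonated, chlorochromate adds to the oxocarbenium carbon C6 and the chromate ester collapses to the carbonyl; the proton should enter axially on the ring A face opposite the C12 methylene, giving the trans fusion (H5 anti to H10), which is also the more stable C5 epimer.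

Step 14
Reactants: 20 trans-fused lactone of series A
Product: 21 C11 carboxylic acid of series A (ketal retained)
Conditions: tris(dimethylamino)sulfonium difluorotrimethylsilicate, DMF, 0 °C → rt; aqueous NaH2PO4 work-up
Reagents that add atoms: none
Why: Fluoride-induced fragmentation of the 2-(trimethylsilyl)ethyl ester (attack at silicon, loss of ethene) with a non-basic anhydrous fluoride source, so that the enolisable C5–H next to the ketal oxygen and the lactone are not disturbed.

**Series B (alcohol half, from (S)-cryptone)**

Step 15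
Reactants: 6 4-isopropylcyclohexanone
Product: 23 (R)-4-isopropyl-1-(trimethylsilyloxy)cyclohex-1-ene, via lithium (R)-enolate 22 (not isolated)
Conditions: (S,S)-bis(1-phenylethyl)amine, n-BuLi, LiCl, THF, −78 °C; 6; then Me3SiCl, −78 °C
Reagents that add atoms: chlorotrimethylsilane, C[Si](C)(C)Cl
Why: The same chiral lithium amide desymmetrisation as in step 3 with the antipodal amide, which should remove the other enantiotopic proton and set C1′ in the mirror-image sense.

Step 16
Reactants: 23 (R)-4-isopropyl-1-(trimethylsilyloxy)cyclohex-1-ene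
Product: 24 (S)-cryptone [(S)-4-isopropylcyclohex-2-en-1-one]
Conditions: Pd(OAc)2 (10 mol %), O2 (1 atm), DMSO, rt
Reagents that add atoms: none
Why: Aerobic Saegusa–Ito dehydrogenation as in step 4, regiospecific for the enol ether side and without effect on C1′.

Step 17
Reactants: 24 (S)-cryptone; 10 formaldehyde (37 % aqueous)
Product: 25 (S)-2-(hydroxymethyl)-4-isopropylcyclohex-2-en-1-one
Conditions: 4-(dimethylamino)pyridine (0.2 equiv), THF/H2O (1:1), rt
Reagents that add atoms: none
Why: Morita–Baylis–Hillman hydroxymethylation at C5′ as in step 5; no stereocentre is formed.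

Step 18
Reactants: 25 (S)-2-(hydroxymethyl)-4-isopropylcyclohex-2-en-1-one
Product: 26 (S)-2-[(tert-butyldimethylsilyloxy)methyl]-4-isopropylcyclohex-2-en-1-one
Conditions: t-BuMe2SiCl, imidazole, CH2Cl2, 0 °C → rt
Reagents that add atoms: tert-butyldimethylsilyl chloride, CC(C)(C)[Si](C)(C)Cl
Why: Silylation of the primary alcohol as in step 6.

Step 19
Reactants: 5 sulfonium bromide; 26 silyl ether of series B
Product: 27 cyclopropyl ketone of series B (enantiomer of 13)
Conditions: 5 (1.3 equiv), Cs2CO3, MeCN, 0 °C → rt
Reagents that add atoms: none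
Why: Sulfur-ylide cyclopropanation (Michael-initiated ring closure) with a second portion of salt 5 as in step 7; attack anti to the C1′ isopropyl group and exo placement of the acrylate set C5′, C9′ and C10′ in the mirror-image sense.

Step 20
Reactants: 27 cyclopropyl ketone of series B
Product: 29 C4′,C12′-diol of series B (enantiomer of 15), via silane adduct 28 (not isolated)
Conditions: (i-PrO)Me2SiCH2MgCl, CeCl3, THF, −78 → 0 °C; then 30 % H2O2, KF, KHCO3, THF/MeOH, rt
Reagents that add atoms: (isopropoxydimethylsilyl)methylmagnesium chloride, CC(C)O[Si](C)(C)C[Mg]Cl; hydrogen peroxide, OO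
Why: Grignard 1,2-addition anti to the cyclopropane followed by Tamao–Fleming oxidation as in step 8, setting C4′ with C12′ cis to C6′.

Step 21
Reactants: 29 C4′,C12′-diol of series B
Product: 30 isopropylidene ketal of series B
Conditions: 2-methoxypropene, pyridinium p-toluenesulfonate (cat.), CH2Cl2, 0 °C
Reagents that add atoms: 2-methoxypropene, COC(C)=C
Why: Acid-catalysed ketalisation of the 1,2-diol as in step 9.

Step 22
Reactants: 30 isopropylidene ketal of series B
Product: 31 C6′ primary alcohol of series B
Conditions: HF·pyridine, pyridine, THF, 0 °C → rt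
Reagents that add atoms: none
Why: Buffered hydrogen fluoride desilylation as in step 10, selective for the silyl ether over the silylethyl ester.

Step 23
Reactants: 31 C6′ primary alcohol of series B
Product: 32 cis-vinylcyclopropanecarbaldehyde of series B
Conditions: Dess–Martin periodinane, CH2Cl2, 0 °C; cold aqueous NaHCO3/Na2S2O3 work-up
Reagents that add atoms: none
Why: Dess–Martin oxidation as in step 11.

Step 24
Reactants: 32 cis-vinylcyclopropanecarbaldehyde of series B
Product: 33 ring-fused 2,5-dihydrooxepine of series B
Conditions: PhMe, 70 °C, argon, base-washed glassware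
Reagents that add atoms: none
Why: The mirror image of step 12: retro-Claisen [3,3] ring expansion of the cis-vinylcyclopropanecarbaldehyde forms ring B′ without creating a stereocentre.

Step 25
Reactants: 33 ring-fused 2,5-dihydrooxepine of series B
Product: 34 trans-fused lactone of series B (1S,4R,5R,10R)
Conditions: pyridinium chlorochromate [C5H5NH][CrO3Cl], 4 Å molecular sieves, CH2Cl2, rt
Reagents that add atoms: pyridinium chlorochromate, [O-][Cr](=O)(=O)Cl.c1cc[nH+]cc1
Why: Hexavalent chromium oxidation of the enol ether to the lactone as in step 13, with axial protonation at C5′ giving the trans ring fusion.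

Step 26
Reactants: 34 trans-fused lactone of series B
Product: 35 C4′,C12′-diol lactone of series B (silylethyl ester retained)
Conditions: AcOH/H2O (4:1), 35 °C
Reagents that add atoms: none
Why: Mild acid hydrolysis of the isopropylidene ketal, which leaves the 2-(trimethylsilyl)ethyl ester and the lactone intact; the contact time is kept short so that the freed C12′ hydroxyl does not engage the lactone carbonyl.

**Union and deprotection**

Step 27
Reactants: 21 C11 carboxylic acid of series A; 35 C4′,C12′-diol lactone of series B
Product: 37 protected heterodimer (C11–O–C12′ ester), via mixed anhydride 36 (not isolated)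
Conditions: 2,4,6-trichlorobenzoyl chloride, Et3N, THF, rt; then 35, 4-(dimethylamino)pyridine, PhMe, rt
Reagents that add atoms: none
Why: Yamaguchi esterification: the mixed anhydride of the hindered unsaturated acid is attacked, under acyl-transfer catalysis, by the primary C12′ hydroxyl in preference to the tertiary C4′ hydroxyl; the heterochiral pairing is fixed by the choice of the two series and no stereocentre is created.

Step 28
Reactants: 37 protected heterodimer
Product: 38 heterodimer C11′ acid (ketal retained)
Conditions: tris(dimethylamino)sulfonium difluorotrimethylsilicate, DMF, 0 °C; aqueous NaH2PO4 work-up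
Reagents that add atoms: none
Why: The fluoride-induced ester fragmentation of step 14, now freeing the C11′ acid under conditions mild enough for the two lactones and the inter-half ester.

Step 29
Reactants: 38 heterodimer C11′ acid
Product: 39 CNP0340505.1
Conditions: AcOH/H2O (4:1), 35 °C
Reagents that add atoms: none
Why: Mild acid hydrolysis of the isopropylidene ketal as in step 26 uncovers the C4/C12 diol and completes the target; a short reaction time guards against transfer of the ring B acyl group to the new primary hydroxyl.

**Compound list**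

1 | 2-(bromomethyl)acrylic acid | C=C(CBr)C(=O)O | starting material
2 | 2-(trimethylsilyl)ethanol | C[Si](C)(C)CCO | starting material
3 | 2-(bromomethyl)acryloyl chloride | C=C(CBr)C(=O)Cl | intermediate (not isolated)
4 | 2-(trimethylsilyl)ethyl 2-(bromomethyl)acrylate | C=C(CBr)C(=O)OCC[Si](C)(C)C | intermediate
5 | 1-{2-[(2-trimethylsilylethoxy)carbonyl]allyl}tetrahydrothiophenium bromide | C=C(C[S+]1CCCC1)C(=O)OCC[Si](C)(C)C.[Br-] | intermediate
6 | 4-isopropylcyclohexanone | CC(C)C1CCC(=O)CC1 | starting material
7 | lithium (S)-4-isopropylcyclohex-1-en-1-olate | CC(C)[C@H]1CCC(O[Li])=CC1 | intermediate (not isolated)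
8 | (S)-4-isopropyl-1-(trimethylsilyloxy)cyclohex-1-ene | CC(C)[C@H]1CCC(O[Si](C)(C)C)=CC1 | intermediate
9 | (R)-cryptone, (R)-4-isopropylcyclohex-2-en-1-one | CC(C)[C@H]1CCC(=O)C=C1 | intermediate
10 | formaldehyde | C=O | starting material
11 | (R)-2-(hydroxymethyl)-4-isopropylcyclohex-2-en-1-one | CC(C)[C@H]1CCC(=O)C(CO)=C1 | intermediate
12 | (R)-2-[(tert-butyldimethylsilyloxy)methyl]-4-isopropylcyclohex-2-en-1-one | CC(C)[C@H]1CCC(=O)C(CO[Si](C)(C)C(C)(C)C)=C1 | intermediate
13 | cyclopropyl ketone, series A: 2-(trimethylsilyl)ethyl 2-[1-(tert-butyldimethylsilyloxymethyl)-5-isopropyl-2-oxobicyclo[4.1.0]heptan-7-yl]acrylate; cyclopropane C5–C9–C10 anti to isopropyl, acrylate exo on C9 and cis to C6, C1 R | CC(C)[C@H]1CCC(=O)[C@]2(CO[Si](C)(C)C(C)(C)C)[C@@H](C(=C)C(=O)OCC[Si](C)(C)C)[C@H]12 | intermediate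
14 | silane adduct, series A: tertiary C4 alcohol bearing CH2SiMe2(O-i-Pr), C12 cis to C6 | CC(C)[C@H]1CC[C@@](O)(C[Si](C)(C)OC(C)C)[C@]2(CO[Si](C)(C)C(C)(C)C)[C@@H](C(=C)C(=O)OCC[Si](C)(C)C)[C@H]12 | intermediate (not isolated)
15 | C4,C12-diol, series A: C12H2OH cis to C6, tertiary OH cis to the cyclopropane | CC(C)[C@H]1CC[C@@](O)(CO)[C@]2(CO[Si](C)(C)C(C)(C)C)[C@@H](C(=C)C(=O)OCC[Si](C)(C)C)[C@H]12 | intermediate
16 | isopropylidene ketal of 15 (spiro-dioxolane at C4), series A | CC(C)[C@H]1CC[C@@]3(COC(C)(C)O3)[C@]2(CO[Si](C)(C)C(C)(C)C)[C@@H](C(=C)C(=O)OCC[Si](C)(C)C)[C@H]12 | intermediate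
17 | C6 primary alcohol, series A (ketal, silylethyl ester) | CC(C)[C@H]1CC[C@@]3(COC(C)(C)O3)[C@]2(CO)[C@@H](C(=C)C(=O)OCC[Si](C)(C)C)[C@H]12 | intermediate
18 | cis-vinylcyclopropanecarbaldehyde, series A: formyl C6 on C5 cis to the acrylate on C9 | CC(C)[C@H]1CC[C@@]3(COC(C)(C)O3)[C@]2(C=O)[C@@H](C(=C)C(=O)OCC[Si](C)(C)C)[C@H]12 | intermediate
19 | ring-fused 2,5-dihydrooxepine, series A, (1R,4S,10S): enol ether C5=C6, enoate C8=C9 | CC(C)[C@H]1CC[C@@]3(COC(C)(C)O3)C2=COCC(C(=O)OCC[Si](C)(C)C)=C[C@H]12 | intermediate
20 | trans-fused lactone, series A, (1R,4S,5S,10S), ketal and 2-(trimethylsilyl)ethyl ester | CC(C)[C@H]1CC[C@@]3(COC(C)(C)O3)[C@H]2C(=O)OCC(C(=O)OCC[Si](C)(C)C)=C[C@H]12 | intermediate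
21 | C11 carboxylic acid, series A, (1R,4S,5S,10S), ketal retained | CC(C)[C@H]1CC[C@@]3(COC(C)(C)O3)[C@H]2C(=O)OCC(C(=O)O)=C[C@H]12 | intermediate
22 | lithium (R)-4-isopropylcyclohex-1-en-1-olate | CC(C)[C@@H]1CCC(O[Li])=CC1 | intermediate (not isolated)
23 | (R)-4-isopropyl-1-(trimethylsilyloxy)cyclohex-1-ene | CC(C)[C@@H]1CCC(O[Si](C)(C)C)=CC1 | intermediate
24 | (S)-cryptone, (S)-4-isopropylcyclohex-2-en-1-one | CC(C)[C@@H]1CCC(=O)C=C1 | intermediate
25 | (S)-2-(hydroxymethyl)-4-isopropylcyclohex-2-en-1-one | CC(C)[C@@H]1CCC(=O)C(CO)=C1 | intermediate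
26 | (S)-2-[(tert-butyldimethylsilyloxy)methyl]-4-isopropylcyclohex-2-en-1-one | CC(C)[C@@H]1CCC(=O)C(CO[Si](C)(C)C(C)(C)C)=C1 | intermediate
27 | cyclopropyl ketone, series B (enantiomer of 13) | CC(C)[C@@H]1CCC(=O)[C@@]2(CO[Si](C)(C)C(C)(C)C)[C@H](C(=C)C(=O)OCC[Si](C)(C)C)[C@@H]12 | intermediate
28 | silane adduct, series B (enantiomer of 14) | CC(C)[C@@H]1CC[C@](O)(C[Si](C)(C)OC(C)C)[C@@]2(CO[Si](C)(C)C(C)(C)C)[C@H](C(=C)C(=O)OCC[Si](C)(C)C)[C@@H]12 | intermediate (not isolated)
29 | C4′,C12′-diol, series B (enantiomer of 15) | CC(C)[C@@H]1CC[C@](O)(CO)[C@@]2(CO[Si](C)(C)C(C)(C)C)[C@H](C(=C)C(=O)OCC[Si](C)(C)C)[C@@H]12 | intermediate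
30 | isopropylidene ketal, series B (enantiomer of 16) | CC(C)[C@@H]1CC[C@]3(COC(C)(C)O3)[C@@]2(CO[Si](C)(C)C(C)(C)C)[C@H](C(=C)C(=O)OCC[Si](C)(C)C)[C@@H]12 | intermediate
31 | C6′ primary alcohol, series B (enantiomer of 17) | CC(C)[C@@H]1CC[C@]3(COC(C)(C)O3)[C@@]2(CO)[C@H](C(=C)C(=O)OCC[Si](C)(C)C)[C@@H]12 | intermediate
32 | cis-vinylcyclopropanecarbaldehyde, series B (enantiomer of 18) | CC(C)[C@@H]1CC[C@]3(COC(C)(C)O3)[C@@]2(C=O)[C@H](C(=C)C(=O)OCC[Si](C)(C)C)[C@@H]12 | intermediate
33 | ring-fused 2,5-dihydrooxepine, series B (enantiomer of 19) | CC(C)[C@@H]1CC[C@]3(COC(C)(C)O3)C2=COCC(C(=O)OCC[Si](C)(C)C)=C[C@@H]12 | intermediate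
34 | trans-fused lactone, series B, (1S,4R,5R,10R) (enantiomer of 20) | CC(C)[C@@H]1CC[C@]3(COC(C)(C)O3)[C@@H]2C(=O)OCC(C(=O)OCC[Si](C)(C)C)=C[C@@H]12 | intermediate
35 | C4′,C12′-diol lactone, series B, (1S,4R,5R,10R), 2-(trimethylsilyl)ethyl ester | CC(C)[C@@H]1CC[C@](O)(CO)[C@@H]2C(=O)OCC(C(=O)OCC[Si](C)(C)C)=C[C@@H]12 | intermediate
36 | mixed anhydride of acid 21 with 2,4,6-trichlorobenzoic acid | CC(C)[C@H]1CC[C@@]3(COC(C)(C)O3)[C@H]2C(=O)OCC(C(=O)OC(=O)c4c(Cl)cc(Cl)cc4Cl)=C[C@H]12 | intermediate (not isolated)
37 | protected heterodimer: C11 of half A esterified with O–C12′ of half B; ketal on half A, 2-(trimethylsilyl)ethyl ester on half B | CC(C)[C@H]1CC[C@@]3(COC(C)(C)O3)[C@H]2C(=O)OCC(C(=O)OC[C@@]5(O)CC[C@@H](C(C)C)[C@@H]6C=C(C(=O)OCC[Si](C)(C)C)COC(=O)[C@H]65)=C[C@H]12 | intermediate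
38 | heterodimer with free C11′ acid, ketal on half A | CC(C)[C@H]1CC[C@@]3(COC(C)(C)O3)[C@H]2C(=O)OCC(C(=O)OC[C@@]5(O)CC[C@@H](C(C)C)[C@@H]6C=C(C(=O)O)COC(=O)[C@H]65)=C[C@H]12 | intermediate
39 | CNP0340505.1, (1R,4S,5S,10S;1′S,4′R,5′R,10′R) | CC(C)[C@H]1CC[C@@](O)(CO)[C@H]2C(=O)OCC(C(=O)OC[C@@]3(O)CC[C@@H](C(C)C)[C@@H]4C=C(C(=O)O)COC(=O)[C@H]43)=C[C@H]12 | target

**Count and risks**

Total step count: 29. Longest linear sequence: 15 steps (steps 3–14 then 27–29; equally steps 15–26 then 27–29).

The three most fragile operations each occur once per enantiomeric series.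

1. Steps 7 and 19 (cyclopropanation). Conjugate addition to an α-substituted, γ-branched enone is slow, so self-condensation of the ylide with its own salt, attack at the carbonyl carbon, or loss of silanolate from the intermediate enolate may outrun ring closure. The fallback raises the acceptor reactivity by geminal diacyl activation and leaves the route at 11. Dess–Martin oxidation gives the 2-formyl enone F1. Its reaction with salt 5 and Cs2CO3 at low temperature is a cyclopropanation of a doubly activated alkene and should give the keto aldehyde F2. As a 1,1-diacyl-2-vinylcyclopropane this rearranges in the flask to the vinylogous ester dihydrooxepine F3. Axial 1,2-addition of the silylmethyl Grignard reagent with CeCl3 to the C4 carbonyl, on the face of H10, gives the silane adduct F4. Tamao–Fleming oxidation gives the diol F5, and ketalisation with 2-methoxypropene returns to the route at 19. In the mirror-image series the same detour runs from 25 through the formyl enone F6, the keto aldehyde F7, the vinylogous ester F8, the silane adduct F9 and the diol F10 to 33.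

2. Steps 12 and 24 (retro-Claisen ring expansion). The valence equilibrium may remain on the aldehyde side, or prolonged heating may erode the material through other thermal channels before conversion is complete. The fallback couples the rearrangement to an irreversible oxidation and isolates neither valence isomer. Alcohol 17 is treated with an excess of pyridinium chlorochromate in warm 1,2-dichloroethane. The reagent first oxidises the alcohol to aldehyde 18, and each portion of dihydrooxepine 19 that forms is oxidised at once to lactone 20, so the equilibrium is drained. The detour leaves at 17 and comes back at 20 (31 to 34 in the mirror series) and makes no new compound.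

3. Steps 13 and 25 (enol ether to lactone). Under the acidic chromium reagent the allylic C4–O bond of the ketal may ionise to a conjugated oxocarbenium ion, or the allylic C7 methylene may be attacked. The fallback avoids chromium and leaves at 19. Addition of anhydrous hydrogen peroxide across the enol ether, with a trace of pyridinium p-toluenesulfonate at low temperature, gives the hydroperoxy acetal F11, with C5 protonated as in step 13. Acetic anhydride and triethylamine convert it through the peracetate F12 into lactone 20 by base-induced elimination across the O–O bond. In the mirror series 33 gives the hydroperoxy acetal F13 and the peracetate F14 and then 34.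

Further compounds
F1 | step 7 | (R)-3-isopropyl-6-oxocyclohex-1-ene-1-carbaldehyde | CC(C)[C@H]1CCC(=O)C(C=O)=C1
F2 | step 7 | keto aldehyde cyclopropane, series A (C4 ketone and C6 formyl on C5, acrylate exo on C9; not isolated) | CC(C)[C@H]1CCC(=O)[C@]2(C=O)[C@@H](C(=C)C(=O)OCC[Si](C)(C)C)[C@H]12
F3 | step 7 | vinylogous ester dihydrooxepine, series A (C4 ketone conjugated with enol ether C5=C6) | CC(C)[C@H]1CCC(=O)C2=COCC(C(=O)OCC[Si](C)(C)C)=C[C@H]12
F4 | step 7 | silane adduct of F3 (tertiary C4 alcohol bearing CH2SiMe2(O-i-Pr)) | CC(C)[C@H]1CC[C@@](O)(C[Si](C)(C)OC(C)C)C2=COCC(C(=O)OCC[Si](C)(C)C)=C[C@H]12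
F5 | step 7 | C4,C12-diol dihydrooxepine, series A | CC(C)[C@H]1CC[C@@](O)(CO)C2=COCC(C(=O)OCC[Si](C)(C)C)=C[C@H]12
F6 | step 19 | (S)-3-isopropyl-6-oxocyclohex-1-ene-1-carbaldehyde | CC(C)[C@@H]1CCC(=O)C(C=O)=C1
F7 | step 19 | keto aldehyde cyclopropane, series B (enantiomer of F2; not isolated) | CC(C)[C@@H]1CCC(=O)[C@@]2(C=O)[C@H](C(=C)C(=O)OCC[Si](C)(C)C)[C@@H]12
F8 | step 19 | vinylogous ester dihydrooxepine, series B (enantiomer of F3) | CC(C)[C@@H]1CCC(=O)C2=COCC(C(=O)OCC[Si](C)(C)C)=C[C@@H]12
F9 | step 19 | silane adduct of F8 (enantiomer of F4) | CC(C)[C@@H]1CC[C@](O)(C[Si](C)(C)OC(C)C)C2=COCC(C(=O)OCC[Si](C)(C)C)=C[C@@H]12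
F10 | step 19 | C4′,C12′-diol dihydrooxepine, series B (enantiomer of F5) | CC(C)[C@@H]1CC[C@](O)(CO)C2=COCC(C(=O)OCC[Si](C)(C)C)=C[C@@H]12
F0 | step 12 | none | none
F0 | step 24 | none | none
F11 | step 13 | hydroperoxy acetal at C6, series A (C6 configuration open) | CC(C)[C@H]1CC[C@@]3(COC(C)(C)O3)[C@H]2C(OO)OCC(C(=O)OCC[Si](C)(C)C)=C[C@H]12
F12 | step 13 | peracetate of F11 (not isolated) | CC(C)[C@H]1CC[C@@]3(COC(C)(C)O3)[C@H]2C(OOC(C)=O)OCC(C(=O)OCC[Si](C)(C)C)=C[C@H]12
F13 | step 25 | hydroperoxy acetal at C6′, series B (enantiomeric series) | CC(C)[C@@H]1CC[C@]3(COC(C)(C)O3)[C@@H]2C(OO)OCC(C(=O)OCC[Si](C)(C)C)=C[C@@H]12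
F14 | step 25 | peracetate of F13 (not isolated) | CC(C)[C@@H]1CC[C@]3(COC(C)(C)O3)[C@@H]2C(OOC(C)=O)OCC(C(=O)OCC[Si](C)(C)C)=C[C@@H]12
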